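Abbreviations and numbering: TBS = tert-butyldimethylsilyl, TMS = trimethylsilyl. Carbocycle atoms are C1(CH3)=C2H–C3H(aryl)–C4H(aroyl)–C5H(aryl)–C6H2. The target is all-trans (3R,4R,5S) on the cyclohexene and 2R at the flavanone. Numbers go to building blocks and intermediates. Simple reagents are given with SMILES in each step.

Assumption: the sense of induction in steps 5 and 13 is assigned by analogy (iminium additions to benzylideneacetone; (S)-BINAP-type Rh gives (S)-3-arylcyclohexanone). Both antipodes of each catalyst are available, so the other is used if the analogy fails.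

## Retrosynthetic overview

1. Final step: buffered-fluoride removal of seven phenolic TBS groups. The acid- and base-labile flavanone centre should tolerate these conditions.
2. Flavanone C2–aryl bond: catalyst-controlled Rh(I) asymmetric 1,4-addition of the complete aryl boronate to 7-silyloxychromone. The pyranone ring is bought, and 2R is set last.
3. Cyclohexene (bold step; the biomimetic chalcone + dehydroprenyl-diene [4+2] is deliberately not used): the C3–C4 bond forms by 6-endo capture of a tertiary/cinnamyl allyl cation by a tethered silyl enol ether. This fixes the C1=C2 alkene and sets C3 and C4 from C5.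
4. Acyclic precursor: the C1–C2 bond comes from styrenyl-magnesium addition to the methyl ketone of an (S)-1,5-diketone. The C4–C5 bond and the C5 centre come from an organocatalytic decarboxylative Michael addition.
5. Ring order: the arenes and the pyranone are commercial, then the cyclohexene forms (step 10), then the chromanone stereocentre is set (step 13).

## Route

**Step 1**
Reactants: 1, 2,4-dihydroxybenzaldehyde
Product: 2, 2,4-bis(TBSO)benzaldehyde
Conditions: TBSCl (2.5 equiv), imidazole, DMF, rt
Reagents that add atoms: TBSCl, CC(C)(C)[Si](C)(C)Cl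
Why: Standard imidazole-promoted phenol silylation; TBS is chosen because it survives every later step and comes off with buffered fluoride.

**Step 2**
Reactants: 2; 3, 1-(triphenylphosphoranylidene)propan-2-one
Product: 4, (E)-4-[2,4-bis(TBSO)phenyl]but-3-en-2-one
Conditions: toluene, 100 °C
Reagents that add atoms: ylide 3, CC(=O)C=P(c1ccccc1)(c1ccccc1)c1ccccc1
Why: Wittig olefination with a stabilised ylide is neutral, so the aryl silyl ethers survive, and it is E-selective.

**Step 3**
Reactants: 5, 1-(2,4-dihydroxyphenyl)ethanone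
Product: 6, 1-[2,4-bis(TBSO)phenyl]ethanone
Conditions: TBSCl (3 equiv), imidazole, DMAP (cat.), DMF, 40 °C
Reagents that add atoms: TBSCl, CC(C)(C)[Si](C)(C)Cl
Why: Phenol silylation, with mild heating and DMAP to overcome the chelated 2-OH.

**Step 4**
Reactants: 6
Product: 7, 3-[2,4-bis(TBSO)phenyl]-3-oxopropanoic acid
Conditions: LDA (2.2 equiv), THF, –78 °C; CO2 (g); cold 1 M citric acid, 0 °C; used at once
Reagents that add atoms: carbon dioxide, O=C=O
Why: Kinetic enolate carboxylation, in which the second equivalent of base absorbs the acidic proton of the β-keto carboxylate and the cold work-up avoids decarboxylation.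

**Step 5**
Reactants: 4; 7 (1.6 equiv, added in portions)
Product: 8, (3S)-1,3-bis[2,4-bis(TBSO)phenyl]hexane-1,5-dione
Conditions: 9-amino-9-deoxy-epi-quinidine (20 mol %), toluene, rt, 48–72 h (–CO2)
Reagents that add atoms: none (both partners are reactants)
Why: In this organocatalytic decarboxylative Michael addition the cinchona primary amine turns 4 into its iminium ion, the quinuclidinium-bound keto-acid enol attacks one face, and CO2 loss makes the addition irreversible, which sets C5 as (S).

**Step 6**
Reactants: 9, 5-bromo-2,4-dihydroxybenzaldehyde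
Product: 10, 5-bromo-2,4-bis(TBSO)benzaldehyde
Conditions: TBSCl (2.5 equiv), imidazole, DMF, rt
Reagents that add atoms: TBSCl, CC(C)(C)[Si](C)(C)Cl
Why: Standard phenol silylation, with the bromide carried as the later handle for the flavanone.

**Step 7**
Reactants: 10
Product: 11, 1-bromo-2,4-bis(TBSO)-5-[(E)-2-iodoethenyl]benzene
Conditions: CrCl2 (6 equiv), CHI3 (2 equiv), THF, 0 °C → rt
Reagents that add atoms: iodoform, IC(I)I
Why: Takai olefination gives the E-vinyl iodide from aryl aldehydes and leaves the ArBr and silyl ethers untouched.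

**Step 8**
Reactants: 8; 11 (1.4 equiv)
Product: 12, (3S,6E)-7-[5-bromo-2,4-bis(TBSO)phenyl]-1,3-bis[2,4-bis(TBSO)phenyl]-5-hydroxy-5-methylhept-6-en-1-one (about 1:1 at the carbinol carbon)
Conditions: 11, i-PrMgCl·LiCl, THF, –20 → 0 °C; then 8 premixed with LaCl3·2LiCl (1 equiv), THF, –20 → 0 °C
Reagents that add atoms: none
Why: Turbo-Grignard I/Mg exchange retains alkene geometry and ignores the electron-rich ArBr, and the LaCl3-promoted 1,2-addition selects the unhindered methyl ketone over the donor-deactivated, ortho-blocked aryl ketone, while the unselective carbinol centre is erased in step 10.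

**Step 9**
Reactants: 12
Product: 13, the (1Z,3S,6E)-1,5-bis(trimethylsilyloxy)-5-methylhepta-1,6-diene derived from 12 (aryl-ketone Z-silyl enol ether plus tertiary allylic OTMS)
Conditions: TMSOTf (3 equiv), Et3N (5 equiv), CH2Cl2, –20 → 0 °C; cold NaHCO3/pentane work-up; used crude
Reagents that add atoms: TMSOTf, C[Si](C)(C)OS(=O)(=O)C(F)(F)F
Why: Soft enolisation with TMSOTf and amine gives the thermodynamic Z-enol silane at the only enolisable position and caps the alcohol, and excess amine keeps the medium too basic for premature ionisation.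

**Step 10 (key step)**
Reactants: 13
Product: 14, [(1R,2R,6S)-2-[5-bromo-2,4-bis(TBSO)phenyl]-6-[2,4-bis(TBSO)phenyl]-4-methylcyclohex-3-en-1-yl][2,4-bis(TBSO)phenyl]methanone (all-trans; 3R,4R,5S in carbocycle numbering)
Conditions: TMSOTf (10 mol %), CH2Cl2 (2 mM), –78 → –30 °C; Et3N quench; DBU (cat.), toluene, 40 °C only if a C4 epimer is seen (–Me3SiOSiMe3)
Reagents that add atoms: none
Why: Proposed new method: catalytic TMSOTf ionises the tertiary 2,4-disilyloxycinnamyl silyl ether to a delocalised allyl cation whose rotamers interconvert through the covalent C1 triflate, the tethered enol silane captures the benzylic terminus C3 in a 6-endo mode (4-exo attack at C1 is not viable, so the alkene can only be C1=C2), and a half-chair transition state with the A1,3-controlled Z-enol silane, the C5 aryl equatorial and the E-cation aryl pseudo-equatorial gives the all-trans array from C5 alone, with C4 also correctable thermodynamically; the closest known chemistry is Mukaiyama/Reetz-type SN1 α-alkylation of silyl enol ethers with stabilised allyl or benzhydryl cations and the cannabidiol-type capture of 1-methylcyclohexenyl cations.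

**Step 11**
Reactants: 14
Product: 15, the aryl pinacol boronate of 14 (Bpin in place of Br; 3R,4R,5S)
Conditions: B2pin2 (1.5 equiv), PdCl2(dppf) (5 mol %), KOAc (3 equiv), dioxane, 85 °C
Reagents that add atoms: bis(pinacolato)diboron, CC1(C)OB(OC1(C)C)B1OC(C)(C)C(C)(C)O1
Why: Miyaura borylation tolerates the ketone, the trisubstituted alkene and the aryl silyl ethers under anhydrous acetate conditions, and the all-equatorial stereotriad is the thermodynamic one and cannot erode.

**Step 12**
Reactants: 16, 7-hydroxy-4H-chromen-4-one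
Product: 17, 7-(TBSO)-4H-chromen-4-one
Conditions: TBSCl, imidazole, DMF, rt
Reagents that add atoms: TBSCl, CC(C)(C)[Si](C)(C)Cl
Why: Phenol silylation removes the acidic OH, which would otherwise protonate the aryl-rhodium intermediate.

**Step 13**
Reactants: 15; 17 (3 equiv)
Product: 18, the hepta-O-TBS ether of the target (2R; 3R,4R,5S)
Conditions: [RhCl(C2H4)2]2 (2.5 mol %), (R)-MeO-F12-BIPHEP (5.5 mol %), aq K3PO4 (0.5 equiv), toluene/H2O 10:1, 35 °C
Reagents that add atoms: none (water supplies only H)
Why: In this Hayashi–Miyaura asymmetric 1,4-addition to a chromone the aryl-Rh species inserts at C2 on the face dictated by the (R)-bisphosphine, far from and independent of the carbocycle centres, which gives 2R, and any minor enantiomer of 14 becomes a separable diastereomer.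

**Step 14**
Reactants: 18
Product: 19, target: (2R)-2-{5-[(1R,5S,6R)-6-(2,4-dihydroxybenzoyl)-5-(2,4-dihydroxyphenyl)-3-methylcyclohex-2-en-1-yl]-2,4-dihydroxyphenyl}-7-hydroxy-2,3-dihydrochromen-4-one
Conditions: Et3N·3HF (excess), THF/MeCN, 0 °C → rt, argon
Reagents that add atoms: none
Why: Fluoride desilylation of aryl silyl ethers at about pH 4–5 avoids both the phenoxide/enolate retro-oxa-Michael racemisation of the flavanone and acid-induced chroman or ketal formation at the alkene and ketone.

## Compound list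

1 | 2,4-dihydroxybenzaldehyde | O=Cc1ccc(O)cc1O | starting material

2 | 2,4-bis(TBSO)benzaldehyde | O=Cc1ccc(O[Si](C)(C)C(C)(C)C)cc1O[Si](C)(C)C(C)(C)C | intermediate

3 | 1-(triphenylphosphoranylidene)propan-2-one | CC(=O)C=P(c1ccccc1)(c1ccccc1)c1ccccc1 | starting material

4 | (E)-4-[2,4-bis(TBSO)phenyl]but-3-en-2-one | CC(=O)/C=C/c1ccc(O[Si](C)(C)C(C)(C)C)cc1O[Si](C)(C)C(C)(C)C | intermediate

5 | 1-(2,4-dihydroxyphenyl)ethanone | CC(=O)c1ccc(O)cc1O | starting material

6 | 1-[2,4-bis(TBSO)phenyl]ethanone | CC(=O)c1ccc(O[Si](C)(C)C(C)(C)C)cc1O[Si](C)(C)C(C)(C)C | intermediate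

7 | 3-[2,4-bis(TBSO)phenyl]-3-oxopropanoic acid | OC(=O)CC(=O)c1ccc(O[Si](C)(C)C(C)(C)C)cc1O[Si](C)(C)C(C)(C)C | intermediate

8 | (3S)-1,3-bis[2,4-bis(TBSO)phenyl]hexane-1,5-dione | O=C(c1ccc(O[Si](C)(C)C(C)(C)C)cc1O[Si](C)(C)C(C)(C)C)C[C@@H](c1ccc(O[Si](C)(C)C(C)(C)C)cc1O[Si](C)(C)C(C)(C)C)CC(C)=O | intermediate

9 | 5-bromo-2,4-dihydroxybenzaldehyde | O=Cc1cc(Br)c(O)cc1O | starting material

10 | 5-bromo-2,4-bis(TBSO)benzaldehyde | O=Cc1cc(Br)c(O[Si](C)(C)C(C)(C)C)cc1O[Si](C)(C)C(C)(C)C | intermediate

11 | 1-bromo-2,4-bis(TBSO)-5-[(E)-2-iodoethenyl]benzene | I/C=C/c1cc(Br)c(O[Si](C)(C)C(C)(C)C)cc1O[Si](C)(C)C(C)(C)C | intermediate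

12 | (3S,6E)-tertiary allylic alcohol, carbinol epimers | O=C(c1ccc(O[Si](C)(C)C(C)(C)C)cc1O[Si](C)(C)C(C)(C)C)C[C@@H](c1ccc(O[Si](C)(C)C(C)(C)C)cc1O[Si](C)(C)C(C)(C)C)CC(C)(O)/C=C/c1cc(Br)c(O[Si](C)(C)C(C)(C)C)cc1O[Si](C)(C)C(C)(C)C | intermediate

13 | (1Z,3S,6E)-silyl enol ether / allylic OTMS ether | C[Si](C)(C)O/C(c1ccc(O[Si](C)(C)C(C)(C)C)cc1O[Si](C)(C)C(C)(C)C)=C\[C@@H](c1ccc(O[Si](C)(C)C(C)(C)C)cc1O[Si](C)(C)C(C)(C)C)CC(C)(O[Si](C)(C)C)/C=C/c1cc(Br)c(O[Si](C)(C)C(C)(C)C)cc1O[Si](C)(C)C(C)(C)C | intermediate

14 | all-trans (3R,4R,5S) cyclohexene aryl bromide | CC1=C[C@@H](c2cc(Br)c(O[Si](C)(C)C(C)(C)C)cc2O[Si](C)(C)C(C)(C)C)[C@H](C(=O)c2ccc(O[Si](C)(C)C(C)(C)C)cc2O[Si](C)(C)C(C)(C)C)[C@@H](c2ccc(O[Si](C)(C)C(C)(C)C)cc2O[Si](C)(C)C(C)(C)C)C1 | intermediate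

15 | corresponding aryl pinacol boronate | CC1=C[C@@H](c2cc(B3OC(C)(C)C(C)(C)O3)c(O[Si](C)(C)C(C)(C)C)cc2O[Si](C)(C)C(C)(C)C)[C@H](C(=O)c2ccc(O[Si](C)(C)C(C)(C)C)cc2O[Si](C)(C)C(C)(C)C)[C@@H](c2ccc(O[Si](C)(C)C(C)(C)C)cc2O[Si](C)(C)C(C)(C)C)C1 | intermediate

16 | 7-hydroxy-4H-chromen-4-one | O=c1ccoc2cc(O)ccc12 | starting material

17 | 7-(TBSO)-4H-chromen-4-one | O=c1ccoc2cc(O[Si](C)(C)C(C)(C)C)ccc12 | intermediate

18 | hepta-O-TBS target (2R; 3R,4R,5S) | CC1=C[C@@H](c2cc([C@H]3CC(=O)c4ccc(O[Si](C)(C)C(C)(C)C)cc4O3)c(O[Si](C)(C)C(C)(C)C)cc2O[Si](C)(C)C(C)(C)C)[C@H](C(=O)c2ccc(O[Si](C)(C)C(C)(C)C)cc2O[Si](C)(C)C(C)(C)C)[C@@H](c2ccc(O[Si](C)(C)C(C)(C)C)cc2O[Si](C)(C)C(C)(C)C)C1 | intermediate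

19 | CID11157778 | CC1=C[C@@H](c2cc([C@H]3CC(=O)c4ccc(O)cc4O3)c(O)cc2O)[C@H](C(=O)c2ccc(O)cc2O)[C@@H](c2ccc(O)cc2O)C1 | target

## Step count and risks

Total steps: 14.
Longest linear sequence: 9 (steps 1, 2, 5, 8, 9, 10, 11, 13, 14).

Three steps most likely to fail:

1. **Step 10.** The risks are E1 loss to dienes with protodesilylation of the enol silane, oligomerisation, and poor C3/C5 selectivity.
   Fallback: close the ring anionically.
   - Join 8 and aldehyde 10 by a boron aldol at the methyl ketone, followed by MsCl/Et3N elimination to the styryl enone.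
   - Cyclise by intramolecular 6-endo Michael addition of the aryl-ketone enolate (KHMDS).
   - Trap the regiodefined C1=C2 enolate with Comins' reagent.
   - Install the methyl group by Fe- or Pd-catalysed cross-coupling of the enol triflate.

2. **Step 13.** The boronate is the limiting reagent, carries an ortho-silyloxy group and is electron-rich. It may protodeboronate faster than it inserts into the sluggish chromone.
   Fallback: move the stereo-defining event from C–C formation to hydride delivery.
   - Run a Pd(II) oxidative boron-Heck coupling of 15 with 17 to give the flavone.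
   - Set C2 by CuH/DTBM-SEGPHOS asymmetric conjugate reduction of the flavone.

3. **Step 5.** The electron-rich, ortho-substituted enone may react slowly, so background decarboxylation of 7 or low ee is possible.
   Fallback: set C5 by Hayashi–Miyaura arylation.
   - Make (E)-Ar2CO–CH=CH–CH2–C(OCH2CH2O)CH3 by HWE reaction of the β-ketophosphonate of 6 with (2-methyl-1,3-dioxolan-2-yl)acetaldehyde.
   - Add 2,4-bis(TBSO)phenylboronic acid to it under Rh/BINAP catalysis.
   - Hydrolyse the ketal to give 8.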